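(The constants used here stand for no real mixture; the run is a simulation.)

4 questions stand on 2 flasks, which differ in their time of reading.

- ochre: starting material 0.050 M; solid reagent 0.0500 M; time 5.0 min
- blue: starting material 0.050 M; solid reagent 0.0500 M; time 15 min

    2 starting material → homo dimer (k1 = 0.0702 M⁻¹ s⁻¹)
    mono adduct ⇌ isomer of the product (K2 = 0.668, k2 = 0.00115 s⁻¹)
    solid reagent ⇌ partner, rate k3*(cs3 - [partner]) while solid is left; crystals form when [partner] > cs3 (cs3 = 43 mM, k3 = 0.0107 s⁻¹)
    partner + other mono adduct → bis adduct (k4 = 0.00858 M⁻¹ s⁻¹)
    partner + mono adduct → bis adduct (k5 = 0.101 M⁻¹ s⁻¹)
    starting material + partner → other mono adduct (k6 = 0.163 M⁻¹ s⁻¹)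
    starting material + partner → mono adduct (k7 = 0.265 M⁻¹ s⁻¹)

- which of the two there is more of at the end, ochre (mono adduct / bis adduct)
- which of the two there is more of at the end, blue (mono adduct / bis adduct)
- mono adduct at the end, in percent of the starting material charged, ochre
- mono adduct at the end, in percent of the starting material charged, blue

- in percentages every species weighs as the starting material in it: one homo dimer counts as two
- for a step with 2 of a species take k times the square, and two of it per event
- as a solid, counted per litre of solution: solid reagent
- at the start none of the solid reagent is in solution
- run time (ochre): 5.0 min

Hold the mono adduct and the isomer of the product together as one pool, and ask how fast bis adduct formation bleeds it. Start at the early end. Partner climbs on a clock of 1.56 min, shorter than the 2.37 min first half-life of the starting material by dimerising, but you can't ignore that lag. So set the starting material at its charge and partner at half its solubility, and compare the rates: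

share reaching adducts = 56.7%; mono share of these (the selectivity) = 61.9%; made on the mono route = 35.1% of the charge

Take that as born at about 1.56 min. One partner went into each adduct, which leaves 0.0216 M.

Ochre then runs 3.44 min more, less than the 4.02 min relaxation half-life of the pair, so count no return from the isomer:

surviving = exp(−(bis rate + isomer rate) × time) = 50.2%; mono adduct = 17.6%; bis adduct = 11.5%; ahead: mono adduct

Blue runs 13.4 min more, longer than that relaxation half-life, so take the pool as relaxed, with 60.0% of it as mono adduct. In the scheme the isomer of the product has no step with partner, so the bleed runs on that part of the pool. But the bleed spends partner too: a first pass at 0.0216 M keeps 34.8% of the pool, so I take partner at about 0.0159 M on average. That gives the bleed constant, pseudo-first-order, the partner level times the bis constant times the mono part of the pool: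

bleed constant = 0.0578 min⁻¹; pool kept = 46.0%; mono adduct = 9.68%; bis adduct = 19.0%; ahead: bis adduct

The forecast names mono adduct for ochre and bis adduct for blue, with 21% and 12% of mono adduct, higher than my figures on both; its ground for blue is that “the remaining partner steadily converts mono adduct to bis adduct”.

The flask gives 20.8% mono adduct against 10.5% bis adduct in ochre, and 10.9% against 21.8% in blue, so the forecast stands. Blue's pool reads 18.5%, reckoned 16.1%. Now charge the blue flask with 0.12 M of solid reagent, all else held: at the end 23.7% of it stands undissolved and partner reads 0.0419 M, so put the solubility into the bleed constant, which gives 0.156 min⁻¹ and 2.60% mono adduct. That flask reads 2.68%, but its pool reads 7.34% against a reckoned 4.34%.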